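(The numbers in the tables stem from a simulated flask on assumed constants; noise was put on by code.)

Two end values and one trend were asked of me, for the flasks winter and dusk.

| setting | maple | larch | winter | dusk |
|---|---|---|---|---|
| solid electrophile | 0.050 M | 0.050 M | 0.050 M | 0.050 M |
| nucleophile | 0.048 M (fed, over 1.0 h) | 0.076 M (fed, over 1.0 h) | 0.0550 M (fed, over 1.0 h) | 0.110 M (fed, over 1.0 h) |
| remark | run made earlier | run made earlier |  |  |
| time |  |  | 30 h | 30 h |

| run | time / h | solid electrophile / % | product / % |
|---|---|---|---|
| maple | 1.33 | 95.4 | 0 |
| maple | 2.00 | 96.7 | 0.8 |
| maple | 3.00 | 94.2 | 2.3 |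
| maple | 5.00 | 87.4 | 1.7 |
| maple | 10.0 | 80.8 | 7.7 |
| maple | 15.0 | 73.3 | 13.1 |
| larch | 2.50 | 93.7 | 3.1 |
| larch | 5.00 | 90.1 | 3.9 |
| larch | 8.00 | 86.3 | 8.6 |
| larch | 10.0 | 81.6 | 11.1 |
| larch | 12.0 | 77.3 | 14.8 |
| larch | 15.0 | 73.0 | 18.9 |

(scatter of a reading: 1 percentage point)

- part of the solid electrophile that has reacted (what has only dissolved counts as not reacted) at the end, winter
- part of the solid electrophile that has reacted (what has only dissolved counts as not reacted) at the end, dusk
- what raising the concentration of nucleophile from its lowest to its highest value here does to the part of the solid electrophile that has reacted (what has only dissolved counts as not reacted) (changes below 5 percentage points count as none) (it falls / it rises / no change)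

- at the start none of the solid electrophile is in solution
- what has only dissolved of solid electrophile counts as not reacted
- what has gone from electrophile into another species counts as reacted, even if it can come back

1. I began with the rate at which solid disappeared. Averaged over maple and larch, it was 0.0225 /h of the charge up to 5.00 h. The later rate, s, was 0.0161 /h between 10.0 h and 15.0 h, a slowing by a factor of 0.716. I held s to the end, which put the solid lost in winter and dusk at L = 51.0%.

2. Dissolved material counts as not reacted, so I read solid lost minus product at 15.0 h as a standing stock of unreacted material: 13.6% in maple and 8.10% in larch, smaller in larch. Dividing s by the stock and by the nucleophile charge c gave the catch constant k, the turnovers of that stock per hour per molar of charge: 2.54 /M/h, a reading that carries the scatter. Holding the nucleophile at its charge c, I treated the stock as pseudo-first-order, with rate constant kc.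

3. Turnovers by the end, N = kct, were 4.19 in winter and 8.38 in dusk. So I took the stock as standing at S = s/(kc): 11.5% in winter and 5.76% in dusk. My reckoning L − S gave 39.5% for winter and 45.2% for dusk, a rise of 5.7 percentage points, just above the margin.

4. The forecast differed from my reckoning: 47% (40% to 54%) for winter, 48% (42% to 55%) for dusk, and no change: “I expect no meaningful trend”.

5. Winter gave 37.1% and dusk 48.6%; the trend was: it rises, by 12 points.

    nucleophile + acid set free ⇌ protonated nucleophile, settled at all times (K = 12000 /M)
    electrophile ⇌ dormant form (K = 0.490, k = 0.0127 /min)
    solid electrophile ⇌ electrophile, rate k3*(cs3 - [electrophile]) while solid is left; crystals form when [electrophile] > cs3 (solubility = 13.0 mM, k = 0.00141 /min)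
    electrophile + nucleophile → acid set free + product (k = 0.0669 /M/min)

Solid lost minus product is electrophile and dormant form together, and the dormant form counts as reacted. At the end that stock stood at 15.8% in winter against S of 11.5%, and at 8.90% in dusk against S of 5.76%. For the neighbouring flask, like dusk but with 0.19 M of nucleophile, the same reckoning gave kc = 0.483 /h, hence 14.5 turnovers and S of 3.34%. That flask ended with 55.5% reacted and with electrophile and dormant form together at 5.05%.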